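**Retrosynthetic overview**

1. 2-Nonadecyl-1,4-benzoquinone ⇐ 4-amino-2-nonadecylphenol (oxidation, C=NH exchanged for C=O by water) ⇐ 4-nitro-2-nonadecylphenol (hydrogenation); the nitrogen is a removable placeholder for one quinone oxygen.
2. Key disconnection: both ring C=C bonds of the quinone, the unsubstituted CH=CH bond and the C(nonadecyl)=CH bond, are cut together. In the nitrophenol these are the two ortho–meta bonds relative to OH. This leads to docosan-2-one (its C=O carbon with both α-carbons, CH3 and CH2) and the nitromalonaldehyde anion (two CHO carbons flanking C–NO2), joined by a [3+3] benzannulation through double aldol condensation.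
3. Enabling feature: the six-membered ring holds its two carbonyl carbons para (ring positions 1 and 4). It therefore consists of two C–C(X)–C triads joined only through the two C=C bonds, and each of these bonds links a carbon α to one carbonyl with a carbon α to the other. The nonadecyl group sits on an α-carbon of one triad, which is thus simply a methyl alkyl ketone.
4. Ring formation: the only ring (the carbocycle) is formed in step 2 from two acyclic three-carbon units; the ketone comes from docos-1-ene by Tsuji–Wacker oxidation.

Key step: step 2

Remark: the target has no stereocentre, so no stereocontrol is needed; sodium nitromalonaldehyde monohydrate, Na[O2N–C(CHO)2]·H2O, is taken as a purchasable reagent (impact-sensitive, to be handled moist and in small portions).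

**Route**

Step 1
Reactants: 1 docos-1-ene
Product: 2 docosan-2-one
Conditions: PdCl2 (10 mol %), CuCl (30 mol %), O2 (1 atm), DMA/H2O 7:1, 60 °C
Reagents that add atoms: water, O (carbonyl oxygen, delivered by hydroxypalladation; dioxygen, O=O, is the terminal oxidant)
Why: Tsuji–Wacker oxidation: Markovnikov hydroxypalladation of the unhindered terminal alkene by divalent palladium and β-hydride elimination should give the methyl ketone, while CuCl/O2 return zerovalent palladium to the divalent state; unfunctionalised long-chain 1-alkenes are standard substrates.

Step 2
Reactants: 2 docosan-2-one; 3 sodium nitromalonaldehyde monohydrate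
Product: 5 4-nitro-2-nonadecylphenol, via open-chain nitronate 4 (not isolated)
Conditions: 3 (1.5 equiv), NaOH (2 equiv), EtOH/THF/H2O, 40 °C, 3–5 d, N2; then 2 M HCl
Reagents that add atoms: none
Why: Hydroxide enolises 2, whose methyl α-carbon should first condense (aldol addition, dehydration) with one formyl group of the nitromalonaldehyde anion to give the open-chain nitronate 4; after enolisation at the α-methylene carbon, a second, intramolecular aldol condensation onto the remaining formyl group, loss of water and tautomerisation should deliver the 4-nitrophenolate. The closest known reaction type is the classical condensation of sodium nitromalonaldehyde with ketones that carry two enolisable α-carbons (acetone, methyl alkyl ketones, large-ring cycloalkanones) to 4-nitrophenols, a double aldol condensation that amounts to a [3+3] benzannulation. The only ring is closed by a 6-(enolexo)-exo-trig aldol addition onto an aldehyde, which is geometrically possible because the C=C bond of 4 can isomerise within the delocalised anion, and the closure becomes irreversible through aromatisation. No stereocentre is formed. The step needs cross-condensation over self-condensation and complete double condensation: the dialdehyde anion has no enolisable position and carries the most electrophilic carbonyl groups, self-aldol of 2 is reversible, and a six-membered ring can only arise when both α-carbons of one ketone have reacted, so the substitution pattern (alkyl ortho to OH, nitro para to OH) is fixed by connectivity whichever α-carbon reacts first.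

Step 3
Reactants: 5 4-nitro-2-nonadecylphenol
Product: 6 4-amino-2-nonadecylphenol
Conditions: H2 (1 atm), 10% Pd/C, EtOAc/EtOH, rt; filtered under argon and used at once
Reagents that add atoms: none
Why: Heterogeneous catalytic hydrogenation of an aromatic nitro group to the amine; phenol, arene and alkyl chain are inert under these conditions, and exclusion of air should prevent premature oxidation of the electron-rich aminophenol.

Step 4
Reactants: 6 4-amino-2-nonadecylphenol
Product: 8 2-nonadecyl-1,4-benzoquinone, via quinone monoimine 7 (not isolated)
Conditions: FeCl3·6H2O (2.5 equiv), 1 M HCl/THF 1:1, 0 °C to rt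
Reagents that add atoms: water, O
Why: Oxidation of a p-aminophenol to the p-quinone: two one-electron oxidations by FeCl3 should give the quinone monoimine 7, whose protonated C=N bond is hydrolysed by the aqueous acid, the nitrogen leaving as ammonium; the alkyl chain and the product quinone are inert to FeCl3.

**Compound list**

1 | docos-1-ene | C=CCCCCCCCCCCCCCCCCCCCC | starting material
2 | docosan-2-one | CC(=O)CCCCCCCCCCCCCCCCCCCC | intermediate
3 | sodium nitromalonaldehyde monohydrate (sodium salt of 2-nitropropanedial, nitronate form, hydrate) | [Na+].O=CC(C=O)=[N+]([O-])[O-].O | starting material
4 | sodium (E)-2-nitro-5-oxopentacos-3-enal nitronate (delocalised anion; the E isomer first formed equilibrates with the Z isomer before ring closure) | CCCCCCCCCCCCCCCCCCCCC(=O)/C=C/C(C=O)=[N+]([O-])[O-].[Na+] | intermediate (not isolated)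
5 | 4-nitro-2-nonadecylphenol | CCCCCCCCCCCCCCCCCCCc1cc(ccc1O)[N+](=O)[O-] | intermediate
6 | 4-amino-2-nonadecylphenol | CCCCCCCCCCCCCCCCCCCc1cc(N)ccc1O | intermediate
7 | 4-imino-2-nonadecylcyclohexa-2,5-dien-1-one (N–H geometry not defined, rapid inversion) | CCCCCCCCCCCCCCCCCCCC1=CC(=N)C=CC1=O | intermediate (not isolated)
8 | 2-nonadecyl-1,4-benzoquinone (2-nonadecylcyclohexa-2,5-diene-1,4-dione) | CCCCCCCCCCCCCCCCCCCC1=CC(=O)C=CC1=O | target

**Count and risks**

Total step count: 4. Longest linear sequence: 4 steps (1 → 2 → 5 → 6 → 8).

The three steps most likely to fail:

First, step 2. The waxy, water-insoluble ketone may mix poorly with the alkaline aqueous phase, so that decomposition of the nitromalonaldehyde salt and stalling after the first condensation outrun ring closure. The fallback builds the ring on a small, water-miscible ketone and grows the chain afterwards. It sets out from 3: condensation of 3 with commercial hex-5-en-2-one under aqueous NaOH at room temperature, then HCl, should give 2-allyl-4-nitrophenol F1. Cross-metathesis of F1 with an excess of octadec-1-ene (second-generation Grubbs catalyst, RuCl2(=CHPh)(PCy3)(H2IMes), CH2Cl2, 40 °C) should give (E)-4-nitro-2-(nonadec-2-en-1-yl)phenol F2; any Z isomer is of no consequence. Hydrogenation of F2 (H2, 10% Pd/C, EtOAc/EtOH) should saturate the alkene and reduce the nitro group in one operation, which returns to the route at 6.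

Second, step 4. The quinone monoimine may be intercepted by unreacted aminophenol (indophenol-type condensation) or may add chloride faster than it is hydrolysed. The fallback removes the nitrogen before the oxidation and brings in the second oxygen by radical oxidation of a phenol. It sets out from 6: diazotisation (NaNO2, aq. HCl/THF, 0 °C) should give 4-hydroxy-3-nonadecylbenzenediazonium chloride F3, which is reduced in the same flask with 50% H3PO2 (0 °C to rt) to 2-nonadecylphenol F4. Teuber oxidation of F4 with potassium nitrosodisulfonate, K2[ON(SO3)2] (2.2 equiv, aq. KH2PO4/acetone, rt), should attack the free para position and return to the route at 8.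

Third, step 1. Migration of the double bond along the chain through palladium hydride species before oxidation, together with slow turnover of the poorly soluble olefin, may lead to regioisomeric internal ketones. The fallback fixes the oxygen at C2 by a polar sequence. It sets out from 1: epoxidation (mCPBA, CH2Cl2, 0 °C to rt) should give racemic 2-icosyloxirane F5; LiAlH4 (THF, 0 °C to rt) should open it at the terminal carbon to racemic docosan-2-ol F6; oxidation with Dess–Martin periodinane (CH2Cl2, rt) returns to the route at 2.

**Further compounds**

F1 | step 2 | 2-allyl-4-nitrophenol | C=CCc1cc(ccc1O)[N+](=O)[O-]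
F2 | step 2 | (E)-4-nitro-2-(nonadec-2-en-1-yl)phenol | CCCCCCCCCCCCCCCC/C=C/Cc1cc(ccc1O)[N+](=O)[O-]
F3 | step 4 | 4-hydroxy-3-nonadecylbenzenediazonium chloride | CCCCCCCCCCCCCCCCCCCc1cc(ccc1O)[N+]#N.[Cl-]
F4 | step 4 | 2-nonadecylphenol | CCCCCCCCCCCCCCCCCCCc1ccccc1O
F5 | step 1 | 2-icosyloxirane (racemic) | CCCCCCCCCCCCCCCCCCCCC1CO1
F6 | step 1 | docosan-2-ol (racemic) | CC(O)CCCCCCCCCCCCCCCCCCCC
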